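**Plan**

- Cuts: both isovalerate O-acyl bonds are cut first (back to a diol). The ring B CH2OH is then traced to a methyl ester, the C(sp)-C5 bond at ring A is cut (Sonogashira), and ring B is opened last at S1(B)-C2(B) and C4(B)-C5(B).
- Labels: ring A carries the butynyl chain. Ring B is S1(B), C2(B) (bonded to ring A), C3(B), C4(B), C5(B) (bearing CH2O).
- Enabling feature: S1(B)-C5(B)-CH2O is an S-C-C(O) triad, the skeleton of a thioglycolate ester. C2(B)-C3(B)-C4(B) is a 3-chloroacrolein grown from the acetyl group of a ring A ketone.
- Forward order: ring A is bought and ring B is closed on it without any metal. The alkyne is then coupled, the ester reduced and both alcohols acylated in one operation.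
- Stereochemistry: the target has no stereocentre and no stereogenic alkene. The only stereo-element en route is the Z geometry of the chloroacrolein, which arises in the chloroformylation and is consumed in the ring closure.

Key step: step 2

**Step 1**
Reactants: 1 2-acetyl-5-bromothiophene
Product: 3 (Z)-3-(5-bromothiophen-2-yl)-3-chloroprop-2-enal, via chloropropeniminium dichlorophosphate 2 (not isolated)
Conditions: POCl3 (3 equiv), DMF, 0 °C to 60 °C; then aq. NaOAc, 0 °C
Reagents that add atoms: N,N-dimethylformamide CN(C)C=O; phosphoryl chloride O=P(Cl)(Cl)Cl; water O
Why: Vilsmeier-Haack-Arnold chloroformylation, in which the enol of the methyl ketone is formylated at CH3 by the chloromethyleneiminium ion, the resulting vinylogous amide is O-activated so that chloride replaces oxygen, and hydrolysis of 2 releases the aldehyde with the thienyl group trans to CHO (Z, chlorine cis to CHO), while ring A stays untouched because both of its alpha positions are occupied and it is acceptor-deactivated.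

**Step 2**
Reactants: 3 (Z)-3-(5-bromothiophen-2-yl)-3-chloroprop-2-enal; 4 methyl thioglycolate
Product: 7 methyl 5'-bromo-2,2'-bithiophene-5-carboxylate, via open-chain vinyl sulfide 5 (not isolated), via hydroxydihydrothiophene 6 (not isolated)
Conditions: 4 (1.05 equiv), K2CO3 (2.5 equiv), DMF, 0 °C to 60 °C
Reagents that add atoms: methyl thioglycolate (4) COC(=O)CS
Why: Carbonate turns 4 into its thiolate, which adds to the chlorine-bearing carbon of 3 (the beta carbon of a vinylogous acid chloride) and expels chloride, an addition-elimination that forms S1(B)-C2(B) and leaves sulfur cis to the formyl group in sulfide 5. The SCH2 group of 5, acidified by the ester and by sulfur, is then deprotonated and its enolate attacks the formyl carbon in a 5-(enolexo)-exo-trig aldol closure that forms C4(B)-C5(B) and gives 6, from which loss of water, driven by aromatisation, delivers ring B with the ester carbon already on C5(B). The closest known reaction type is the Fiesselmann-type thiophene synthesis from beta-chlorovinyl aldehydes and thioglycolate esters, well established for 5-aryl- and 5-hetarylthiophene-2-carboxylates, with the K2CO3/DMF thioglycolate annulation of 2-halobenzaldehydes to benzothiophene-2-carboxylates as a close relative. No stereocentre is created in the product, since the two sp3 centres of 6 vanish on dehydration. The regiochemistry needed (sulfur at the former ketone carbon, carbanion at the formyl carbon) is fixed by the polarity of 3, in which the soft thiolate can only substitute at C-Cl and the only carbonyl within reach of the carbanion is the cis formyl group; a minor E component would still converge because 5 is a push-pull alkene with a low rotation barrier. The chemoselectivity needed is survival of the ring A C-Br bond, secured because the vinylic chloride is far more electrophilic than the bromothiophene carbon, by limiting 4 to a slight excess and by running the substitution stage at 0 °C before warming.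

**Step 3**
Reactants: 7 methyl 5'-bromo-2,2'-bithiophene-5-carboxylate; 8 but-3-yn-1-ol
Product: 9 methyl 5'-(4-hydroxybut-1-yn-1-yl)-2,2'-bithiophene-5-carboxylate
Conditions: 8 (1.3 equiv), PdCl2(PPh3)2 (3 mol %), CuI (5 mol %), Et3N, THF, degassed, 50 °C
Reagents that add atoms: but-3-yn-1-ol (8) C#CCCO
Why: Sonogashira coupling, in which zerovalent palladium formed in situ inserts into the ring A C-Br bond (activated by conjugation to the ester through the bithiophene), the copper acetylide of 8 transmetalates and reductive elimination forms the C(sp)-C(sp2) bond, while the free alcohol and the methyl ester are spectators under amine base.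

**Step 4**
Reactants: 9 methyl 5'-(4-hydroxybut-1-yn-1-yl)-2,2'-bithiophene-5-carboxylate
Product: 10 4-[5'-(hydroxymethyl)-2,2'-bithiophen-5-yl]but-3-yn-1-ol
Conditions: i-Bu2AlH (DIBAL-H, 3.5 equiv), CH2Cl2, -78 °C to 0 °C; then aq. KNaC4H4O6 (potassium sodium tartrate)
Reagents that add atoms: none
Why: DIBAL-H ester reduction, in which one hydride is spent on the free hydroxyl group and two more carry the ester through the aldehyde stage to the aluminium alkoxide of the thenylic alcohol, whereas hydroalumination of an internal alkyne needs heating and should not compete at or below 0 °C.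

**Step 5**
Reactants: 10 4-[5'-(hydroxymethyl)-2,2'-bithiophen-5-yl]but-3-yn-1-ol; 11 3-methylbutanoyl chloride (isovaleryl chloride)
Product: 12 4-(5'-{[(3-methylbutanoyl)oxy]methyl}-2,2'-bithiophen-5-yl)but-3-yn-1-yl 3-methylbutanoate (CNP0154475.0)
Conditions: 11 (2.5 equiv), Et3N (3 equiv), DMAP (10 mol %), CH2Cl2, 0 °C to rt
Reagents that add atoms: 3-methylbutanoyl chloride (11) CC(C)CC(=O)Cl
Why: DMAP-catalysed O-acylation with an acid chloride (nucleophilic catalysis through the acylpyridinium ion) should esterify both unhindered primary alcohols in one operation, and the basic medium keeps the acid-sensitive thenylic C-O bond from ionising.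

**Compound list**

1 | 2-acetyl-5-bromothiophene | CC(=O)c1ccc(Br)s1 | starting material
2 | N-[(2Z)-3-(5-bromothiophen-2-yl)-3-chloroprop-2-en-1-ylidene]-N-methylmethanaminium dichlorophosphate (formed in the flask, not isolated) | C[N+](C)=C/C=C(Cl)/c1ccc(Br)s1.[O-]P(=O)(Cl)Cl | intermediate
3 | (Z)-3-(5-bromothiophen-2-yl)-3-chloroprop-2-enal | O=C/C=C(Cl)/c1ccc(Br)s1 | intermediate
4 | methyl thioglycolate (methyl 2-sulfanylacetate) | COC(=O)CS | starting material
5 | methyl {[(1Z)-1-(5-bromothiophen-2-yl)-3-oxoprop-1-en-1-yl]sulfanyl}acetate (formed in the flask, not isolated) | O=C/C=C(SCC(=O)OC)/c1ccc(Br)s1 | intermediate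
6 | methyl 5-(5-bromothiophen-2-yl)-3-hydroxy-2,3-dihydrothiophene-2-carboxylate (diastereomer mixture, both centres erased on dehydration; formed in the flask, not isolated) | COC(=O)C1SC(=CC1O)c1ccc(Br)s1 | intermediate
7 | methyl 5'-bromo-2,2'-bithiophene-5-carboxylate | COC(=O)c1ccc(-c2ccc(Br)s2)s1 | intermediate
8 | but-3-yn-1-ol | C#CCCO | starting material
9 | methyl 5'-(4-hydroxybut-1-yn-1-yl)-2,2'-bithiophene-5-carboxylate | COC(=O)c1ccc(-c2ccc(C#CCCO)s2)s1 | intermediate
10 | 4-[5'-(hydroxymethyl)-2,2'-bithiophen-5-yl]but-3-yn-1-ol | OCCC#Cc1ccc(-c2ccc(CO)s2)s1 | intermediate
11 | 3-methylbutanoyl chloride (isovaleryl chloride) | CC(C)CC(=O)Cl | starting material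
12 | 4-(5'-{[(3-methylbutanoyl)oxy]methyl}-2,2'-bithiophen-5-yl)but-3-yn-1-yl 3-methylbutanoate | CC(C)CC(=O)OCCC#Cc1ccc(-c2ccc(COC(=O)CC(C)C)s2)s1 | target

**Step count**

Total step count: 5.
Longest linear sequence: 5 steps (1 to 3 to 7 to 9 to 10 to 12).

**Steps most likely to fail**

**Step 1.** Three processes are of concern.
- The ring A bromine may exchange for chlorine while the iminium-activated thiophene sits in a hot, chloride-rich medium.
- Tar may form with excess reagent.
- The chloroacrolein may decompose thermally on concentration or storage.

The fallback splits the one-pot reaction into two mild stages through an isolable vinylogous amide.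
- It sets out from 1. Condensation with N,N-dimethylformamide dimethyl acetal (toluene, reflux) should give (E)-1-(5-bromothiophen-2-yl)-3-(dimethylamino)prop-2-en-1-one F1.
- One equivalent of POCl3 in CH2Cl2 at 0 °C should convert this into iminium salt 2 without heating or a large chloride excess.
- Hydrolysis with aq. NaOAc comes back to the route at 3.

**Step 2.** Three processes are of concern.
- The thiolate may attack the bromine-bearing carbon of ring A, which is activated through conjugation with the formyl group.
- The sequence may stall before dehydration.
- The water released may partly saponify the ester.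

The fallback keeps the same ring closure but carries no halogen through it. Bromine is introduced afterwards by electrophilic substitution.
- It sets out from 4. The partner is made from commercial 2-acetylthiophene F2, which is chloroformylated (POCl3, DMF, then aq. NaOAc) to (Z)-3-chloro-3-(thiophen-2-yl)prop-2-enal F3.
- Condensation of F3 with 4 (K2CO3, DMF) should give methyl 2,2'-bithiophene-5-carboxylate F4.
- NBS in DMF at 0 °C in the dark should brominate the only free alpha position, that of the electron-richer ring A. This comes back to the route at 7.

**Step 4.** Two processes are of concern.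
- The neighbouring aluminium alkoxide may assist hydroalumination of the alkyne.
- Acid may trigger ionisation and oligomerisation at the thenylic position during work-up and chromatography of the polar diol.

The fallback moves the hydride step ahead of the alkyne and makes the endgame convergent.
- It sets out from 7. Reduction with i-Bu2AlH should give (5'-bromo-2,2'-bithiophen-5-yl)methanol F5.
- F5 is acylated at once with 11 (Et3N, DMAP, CH2Cl2) to (5'-bromo-2,2'-bithiophen-5-yl)methyl 3-methylbutanoate F6.
- Separately, 8 and 11 under the same acylation conditions give but-3-yn-1-yl 3-methylbutanoate F7.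
- Sonogashira coupling of F6 with F7 (PdCl2(PPh3)2, CuI, Et3N, THF) comes back to the route directly at 12.

**Further compounds**

F1 | step 1 | (E)-1-(5-bromothiophen-2-yl)-3-(dimethylamino)prop-2-en-1-one | CN(C)/C=C/C(=O)c1ccc(Br)s1
F2 | step 2 | 2-acetylthiophene (commercial) | CC(=O)c1cccs1
F3 | step 2 | (Z)-3-chloro-3-(thiophen-2-yl)prop-2-enal | O=C/C=C(Cl)/c1cccs1
F4 | step 2 | methyl 2,2'-bithiophene-5-carboxylate | COC(=O)c1ccc(-c2cccs2)s1
F5 | step 4 | (5'-bromo-2,2'-bithiophen-5-yl)methanol | OCc1ccc(-c2ccc(Br)s2)s1
F6 | step 4 | (5'-bromo-2,2'-bithiophen-5-yl)methyl 3-methylbutanoate | CC(C)CC(=O)OCc1ccc(-c2ccc(Br)s2)s1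
F7 | step 4 | but-3-yn-1-yl 3-methylbutanoate | C#CCCOC(=O)CC(C)C
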